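**Retrosynthetic overview**
- Target 13 ⇐ hydrogenolysis of tri-O-benzyl flavonol 12; the 3-OH of 12 ⇐ C2=C3 epoxidation and acid opening of flavone 10.
- Pyranone ring of 10 ⇐ oxidative cyclisation of 2'-hydroxychalcone 8.
- Cα–Cβ bond of 8 ⇐ intermolecular Claisen–Schmidt aldol condensation of acetophenone 4 (A ring) with aldehyde 6 (B ring).
- 4 ⇐ phloroacetophenone 1 by 4,6-di-O-benzylation, ortho-iodination at C3 and Cu-mediated methoxylation; 6 ⇐ benzylation of aldehyde 5.
- Ring order: A and B rings are bought as arenes; only the pyranone C ring is built, after the aldol step.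

Assumption: the target SMILES has no stereocentre and no stereogenic double bond, so the compound is achiral and needs no enantiocontrol; intermediates 7, 9 and 11 are racemic and their stereocentres are erased later.

**Step 1**
Reactants: 1 2',4',6'-trihydroxyacetophenone
Product: 2 1-[2,4-bis(benzyloxy)-6-hydroxyphenyl]ethanone
Conditions: BnBr (2.1 eq), K2CO3 (2.5 eq), DMF, 0 °C to rt
Reagents that add atoms: benzyl bromide, BrCc1ccccc1
Why: Williamson etherification takes the two non-chelated phenols, while the third OH, hydrogen-bonded to the ketone, is much less nucleophilic and stays free.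

**Step 2**
Reactants: 2 1-[2,4-bis(benzyloxy)-6-hydroxyphenyl]ethanone
Product: 3 1-[4,6-bis(benzyloxy)-2-hydroxy-3-iodophenyl]ethanone
Conditions: NIS (1.05 eq), DMF, 0 °C to rt, dark
Reagents that add atoms: N-iodosuccinimide, O=C1CCC(=O)N1I
Why: Electrophilic aromatic iodination under neutral conditions goes ortho to the free chelated phenol, whose only open ortho position is C3 (the carbon that becomes C8 of the flavone).

**Step 3**
Reactants: 3 1-[4,6-bis(benzyloxy)-2-hydroxy-3-iodophenyl]ethanone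
Product: 4 1-[4,6-bis(benzyloxy)-2-hydroxy-3-methoxyphenyl]ethanone
Conditions: NaOMe (6 eq, 25% in MeOH), CuBr (0.3 eq), DMF, 110 °C, N2; then aq. HCl
Reagents that add atoms: sodium methoxide, [Na+].[O-]C
Why: Copper-catalysed Ullmann-type methoxylation of an ortho-iodophenol, the reaction that turns 5-halovanillins into syringaldehyde; benzyl ethers and the phenoxide-deactivated ketone tolerate methoxide.

**Step 4**
Reactants: 5 3-hydroxy-4,5-dimethoxybenzaldehyde
Product: 6 3-(benzyloxy)-4,5-dimethoxybenzaldehyde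
Conditions: BnBr (1.2 eq), K2CO3 (1.5 eq), DMF, 60 °C
Reagents that add atoms: benzyl bromide, BrCc1ccccc1
Why: Williamson etherification of the single phenol, so that every oxygen that must end as OH carries benzyl and every OMe is already in place.

**Step 5**
Reactants: 4 1-[4,6-bis(benzyloxy)-2-hydroxy-3-methoxyphenyl]ethanone; 6 3-(benzyloxy)-4,5-dimethoxybenzaldehyde
Product: 8 (E)-1-[4,6-bis(benzyloxy)-2-hydroxy-3-methoxyphenyl]-3-[3-(benzyloxy)-4,5-dimethoxyphenyl]prop-2-en-1-one, via racemic β-hydroxy ketone 7 (not isolated)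
Conditions: 6 (1.2 eq), KOH (50% aq., 10 eq), EtOH/THF, rt, 24–48 h; then cold 1 M HCl
Reagents that add atoms: none
Why: Claisen–Schmidt crossed aldol condensation: the methyl-ketone enolate of 4 adds to the non-enolisable aldehyde 6, and aldol adduct 7 dehydrates by E1cB to the thermodynamically favoured E-chalcone, which erases its stereocentre.

**Step 6**
Reactants: 8 (E)-1-[4,6-bis(benzyloxy)-2-hydroxy-3-methoxyphenyl]-3-[3-(benzyloxy)-4,5-dimethoxyphenyl]prop-2-en-1-one
Product: 10 5,7-bis(benzyloxy)-2-[3-(benzyloxy)-4,5-dimethoxyphenyl]-8-methoxy-4H-chromen-4-one, via racemic flavanone 9 (not isolated)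
Conditions: I2 (0.1 eq), DMSO, 125 °C, 2–4 h; then aq. Na2S2O3
Reagents that add atoms: none
Why: Iodine-catalysed oxidative cyclisation: intramolecular oxa-Michael addition of the 2'-phenol gives flavanone 9, which I2 dehydrogenates to the chromone with DMSO as terminal oxidant, so the C2 stereocentre disappears.

**Step 7**
Reactants: 10 5,7-bis(benzyloxy)-2-[3-(benzyloxy)-4,5-dimethoxyphenyl]-8-methoxy-4H-chromen-4-one
Product: 12 5,7-bis(benzyloxy)-2-[3-(benzyloxy)-4,5-dimethoxyphenyl]-3-hydroxy-8-methoxy-4H-chromen-4-one, via racemic flavone 2,3-epoxide 11 (not isolated)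
Conditions: DMDO (ca. 0.08 M in acetone, 3–4 eq), CH2Cl2, 0 °C to rt; evaporate; then p-TsOH·H2O (0.1 eq), CH2Cl2, rt
Reagents that add atoms: dimethyldioxirane, CC1(C)OO1
Why: Electrophilic epoxidation of the C2=C3 enol-ether bond gives epoxide 11, which under acid opens to the C2 oxocarbenium ion and loses H-3 to give the flavonol, leaving no stereocentre.

**Step 8**
Reactants: 12 5,7-bis(benzyloxy)-2-[3-(benzyloxy)-4,5-dimethoxyphenyl]-3-hydroxy-8-methoxy-4H-chromen-4-one
Product: 13 3,5,7-trihydroxy-2-(3-hydroxy-4,5-dimethoxyphenyl)-8-methoxy-4H-chromen-4-one (CNP0225742.0)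
Conditions: H2 (1 atm), 10% Pd/C, THF/MeOH 1:1, rt
Reagents that add atoms: none
Why: Catalytic hydrogenolysis cleaves the three benzyl aryl ethers, while the methyl ethers, the chromone carbonyl and the tetrasubstituted C2=C3 bond are inert at 1 atm.

**Compound list**
1 | 2',4',6'-trihydroxyacetophenone | CC(=O)c1c(O)cc(O)cc1O | starting material
2 | 1-[2,4-bis(benzyloxy)-6-hydroxyphenyl]ethanone | CC(=O)c1c(O)cc(OCc2ccccc2)cc1OCc1ccccc1 | intermediate
3 | 1-[4,6-bis(benzyloxy)-2-hydroxy-3-iodophenyl]ethanone | CC(=O)c1c(O)c(I)c(OCc2ccccc2)cc1OCc1ccccc1 | intermediate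
4 | 1-[4,6-bis(benzyloxy)-2-hydroxy-3-methoxyphenyl]ethanone | CC(=O)c1c(O)c(OC)c(OCc2ccccc2)cc1OCc1ccccc1 | intermediate
5 | 3-hydroxy-4,5-dimethoxybenzaldehyde | COc1cc(C=O)cc(O)c1OC | starting material
6 | 3-(benzyloxy)-4,5-dimethoxybenzaldehyde | COc1cc(C=O)cc(OCc2ccccc2)c1OC | intermediate
7 | 1-[4,6-bis(benzyloxy)-2-hydroxy-3-methoxyphenyl]-3-[3-(benzyloxy)-4,5-dimethoxyphenyl]-3-hydroxypropan-1-one (racemic aldol adduct) | COc1cc(C(O)CC(=O)c2c(O)c(OC)c(OCc3ccccc3)cc2OCc2ccccc2)cc(OCc2ccccc2)c1OC | intermediate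
8 | (E)-1-[4,6-bis(benzyloxy)-2-hydroxy-3-methoxyphenyl]-3-[3-(benzyloxy)-4,5-dimethoxyphenyl]prop-2-en-1-one | COc1cc(/C=C/C(=O)c2c(O)c(OC)c(OCc3ccccc3)cc2OCc2ccccc2)cc(OCc2ccccc2)c1OC | intermediate
9 | 5,7-bis(benzyloxy)-2-[3-(benzyloxy)-4,5-dimethoxyphenyl]-8-methoxychroman-4-one (racemic flavanone) | COc1cc(C2CC(=O)c3c(OCc4ccccc4)cc(OCc4ccccc4)c(OC)c3O2)cc(OCc2ccccc2)c1OC | intermediate
10 | 5,7-bis(benzyloxy)-2-[3-(benzyloxy)-4,5-dimethoxyphenyl]-8-methoxy-4H-chromen-4-one | COc1cc(-c2cc(=O)c3c(OCc4ccccc4)cc(OCc4ccccc4)c(OC)c3o2)cc(OCc2ccccc2)c1OC | intermediate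
11 | 2,3-epoxide of flavone 10 (racemic, cis-fused oxirane) | COc1cc(C23OC2C(=O)c2c(O3)c(OC)c(OCc3ccccc3)cc2OCc2ccccc2)cc(OCc2ccccc2)c1OC | intermediate
12 | 5,7-bis(benzyloxy)-2-[3-(benzyloxy)-4,5-dimethoxyphenyl]-3-hydroxy-8-methoxy-4H-chromen-4-one | COc1cc(-c2oc3c(OC)c(OCc4ccccc4)cc(OCc4ccccc4)c3c(=O)c2O)cc(OCc2ccccc2)c1OC | intermediate
13 | 3,5,7-trihydroxy-2-(3-hydroxy-4,5-dimethoxyphenyl)-8-methoxy-4H-chromen-4-one | COc1cc(-c2oc3c(OC)c(O)cc(O)c3c(=O)c2O)cc(O)c1OC | target

**Totals**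
Total steps: 8. Longest linear sequence: 7 (steps 1, 2, 3, 5, 6, 7, 8); step 4 is the one-step side branch.

**Three steps most likely to fail**

Step 3 (methoxylation of a doubly ortho-substituted iodophenol that also carries a methyl ketone; the risks are proto-deiodination back to 2 and incomplete conversion). The fallback sets out from 3 and comes back at 10 by moving the C–O coupling to the flavone stage, where there is neither a free phenol nor an enolisable ketone. Iodide 3 is condensed with 6 (KOH, EtOH/THF, rt) to give, through the iodo aldol adduct F1, the 3'-iodochalcone F2. I2/DMSO at 125 °C closes F2 through the 8-iodoflavanone F3 to the 8-iodoflavone F4. F4 is then methoxylated (NaOMe, CuBr, DMF/MeOH, 110 °C) to give 10.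

Step 6 (HI formed from I2 can cleave the peri 5-O-benzyl ether or iodinate the electron-rich rings). The fallback sets out from 8 and comes back at 12, bypassing the flavone altogether by an Algar–Flynn–Oyamada oxidation. Chalcone 8 is treated with 30% H2O2 and aq. NaOH in MeOH/THF at 0 °C to rt. Oxidative ring closure gives the racemic trans-dihydroflavonol F5, which is dehydrogenated in the same flask to flavonol 12. The aurone by-product typical of 6'-alkoxychalcones is removed by chromatography.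

Step 7 (slow epoxidation of a hindered, electron-rich flavone and competing oxidation of benzylic C–H by excess DMDO). The fallback sets out from 10 and comes back at 12 by making C3 the nucleophile instead of attacking it with an electrophilic oxidant. LDA in THF at −78 °C gives the 3-lithioflavone F6. Trapping with B(OMe)3 and an AcOH quench gives the dimethyl flavon-3-ylboronate F7. Oxidation of the C–B bond with H2O2/AcOH gives 12.

**Further compounds**
F1 | step 3 | 1-[4,6-bis(benzyloxy)-2-hydroxy-3-iodophenyl]-3-[3-(benzyloxy)-4,5-dimethoxyphenyl]-3-hydroxypropan-1-one (racemic) | COc1cc(C(O)CC(=O)c2c(O)c(I)c(OCc3ccccc3)cc2OCc2ccccc2)cc(OCc2ccccc2)c1OC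
F2 | step 3 | (E)-1-[4,6-bis(benzyloxy)-2-hydroxy-3-iodophenyl]-3-[3-(benzyloxy)-4,5-dimethoxyphenyl]prop-2-en-1-one | COc1cc(/C=C/C(=O)c2c(O)c(I)c(OCc3ccccc3)cc2OCc2ccccc2)cc(OCc2ccccc2)c1OC
F3 | step 3 | 5,7-bis(benzyloxy)-2-[3-(benzyloxy)-4,5-dimethoxyphenyl]-8-iodochroman-4-one (racemic) | COc1cc(C2CC(=O)c3c(OCc4ccccc4)cc(OCc4ccccc4)c(I)c3O2)cc(OCc2ccccc2)c1OC
F4 | step 3 | 5,7-bis(benzyloxy)-2-[3-(benzyloxy)-4,5-dimethoxyphenyl]-8-iodo-4H-chromen-4-one | COc1cc(-c2cc(=O)c3c(OCc4ccccc4)cc(OCc4ccccc4)c(I)c3o2)cc(OCc2ccccc2)c1OC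
F5 | step 6 | trans-5,7-bis(benzyloxy)-2-[3-(benzyloxy)-4,5-dimethoxyphenyl]-3-hydroxy-8-methoxychroman-4-one (racemic; 2R,3R enantiomer drawn) | COc1cc([C@H]2Oc3c(OC)c(OCc4ccccc4)cc(OCc4ccccc4)c3C(=O)[C@@H]2O)cc(OCc2ccccc2)c1OC
F6 | step 7 | 3-lithio derivative of flavone 10 | COc1cc(-c2oc3c(OC)c(OCc4ccccc4)cc(OCc4ccccc4)c3c(=O)c2[Li])cc(OCc2ccccc2)c1OC
F7 | step 7 | dimethyl {5,7-bis(benzyloxy)-2-[3-(benzyloxy)-4,5-dimethoxyphenyl]-8-methoxy-4-oxo-4H-chromen-3-yl}boronate | COc1cc(-c2oc3c(OC)c(OCc4ccccc4)cc(OCc4ccccc4)c3c(=O)c2B(OC)OC)cc(OCc2ccccc2)c1OC
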